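## Structural features

Spiropreussione B (28) contains a 9-hydroxyphenalen-1-one. Ring A (C1, C2, C3, C3a, C9b, C9a) is the enone ring, and ring B (C3a, C4, C5, C6, C6a, C9b) and ring C (C6a, C7, C8, C9, C9a, C9b) are benzenoid. The C5–C6 edge of ring B is shared with the five-membered ring D, and the opposite edge of ring D is shared with a 4-hydroxycyclopent-2-enone, ring E. Ring E is numbered here E1 (C=O), E2 and E3 (alkene), E4 (tertiary carbinol, bonded to C5) and E5 (methine). The fifth atom of ring D, bonded to C6 and E5, is the spiro carbon of a ketal with 1,8-dihydroxynaphthalene. The two stereocentres, E4 (R) and E5 (S), are neighbours on the D/E fusion bond. Two fused five-membered rings can only be cis, so OH and H are syn, and the stereochemical problem reduces to the absolute configuration at E4, to which the enolisable E5 is tied. E5–H is alpha to E1 and beta to both aryloxy oxygens, so base opens the ketal by loss of naphthoxide. E4–OH is part of a beta-hydroxy ketone, the enone is a Michael acceptor, and the chelated C9–OH/C1=O pair is a vinylogous acid. The real difficulty is to join this base-labile chiral half to a ring B in which five of six carbons bear carbon substituents. The C9 oxygen and the C9a acyl carbon must also be placed side by side although the naphthodioxine is the most electron-rich arene in the molecule. Ring C carries oxygen on C9, the acyl carbon C1 on the adjacent C9a, and two unsubstituted carbons C7 and C8. This is the 1-acyl-2-oxynaphthalene pattern that an ortho-alkynylbenzaldehyde gives with an oxygenated alkyne, so ring C can be the last benzene ring to be made.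

## Logic of the disconnections

28 from 27. The bond cut is the O–ethyl bond on the C9 oxygen. A free C9–OH next to the acyl group would close onto any three-carbon electrophile through oxygen, so it stays an ether until ring A exists. The gain is the removal of the only acidic group. The forward step must dealkylate one aryl ether beside two ketal C–O bonds, and only the ether chelated to C1=O should respond to BCl3.

27 from 26. The bond cut is C3–C3a, which opens ring A. C3a is the peri position of an acylnaphthalene and is conjugated with the C9 oxygen, so it is the natural nucleophile for a carbon at the aldehyde level. The phenalenone becomes a naphthyl ketone with a side chain. The forward step needs an electrophile that closes at or below room temperature in acid, hence an acetal (oxocarbenium ion) rather than a vinylogous amide.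

26 from 25. The bond cut is C2–C3, which leaves a methyl ketone. One carbon is added to the only CH3–C=O unit present. The forward step must enolise this ketone without any free base, because E5–H and the ketal would not survive one.

25 from 22 and 23. The bonds cut are C7–C8 and C9–C9a, which open ring C. The cut removes a whole benzene ring and places C9–O and C9a–acyl by mechanism rather than by arene substitution. A naphthalene becomes a benzene with a formyl and a propynyl group. The forward step must add 23 in one orientation and leave the enone, silyl ether and ketal alone.

22 from 19. The bonds cut are the Si–O bond at E4 and, formally, the C=O of the aldehyde, which returns to a dimethyl acetal. The acetal is what lets the formyl carbon pass through enolate and organolithium chemistry. The forward step should do silylation and unmasking in one buffered operation.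

19 from 18. No skeletal bond is cut: E1 goes from ketone to secondary allylic alcohol. This carbinol is the handle by which the two enantiomers can be told apart, and its oxidation is needed anyway. The forward step must oxidise only one enantiomer.

18 from 16. The bond cut is E3–E4, which opens ring E. The cis fusion makes the closure stereospecific with respect to E5, and a tricycle becomes an indanone with a side chain. The forward step needs an alkenyl anion of Z geometry that adds faster than it deprotonates E5.

16 and 15 from 11 and 13, and 13 from 12. The bond cut is E5–E1, an aldol bond. It joins the three carbons of ring E to the only enolisable position of 11. The forward step must enolise a ketone that has two aryloxy leaving groups in the beta position, so a covalent boron enolate is required.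

11 from 10, and 10 from 8 and 9. The bond cut is the aryl–alkynyl bond at the future C9b. Cross-coupling on an achiral, robust compound keeps amine and copper away from ring E. The forward step needs a leaving group ortho to the formyl group.

8 from 7 and 7 from 6. The bonds cut are S–O and O–CH3. The methoxy group serves first as lithiation director and oxidation activator and only then becomes the leaving group. The demethylation must be selective, which the neighbouring formyl group ensures.

6 from 5. The benzylic C=O at the future E4 is removed. The methylene is para to the methoxy group, which singles it out. The oxidant must spare the aldehyde and the naphthodioxine.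

5 from 3. The bond cut is aryl–CHO (the future C6a–C7). The position lies between two oxygen-based directors. The forward step is a regioselective lithiation.

3 from 1 and 2. The two ketal C–O bonds are cut, which gives two commercial compounds. Putting the ketal on first decides which benzylic carbon becomes the spiro centre. The forward step is an acid-catalysed ketalisation with removal of water.

## Other disconnections considered

Alternative 1: The cut is the C5–E4 bond (aryl–carbinol). In the forward sense the achiral bromide A1 would be treated with Ni(cod)2 (zerovalent nickel), a chiral phosphinooxazoline and Mn, and the arylnickel would add to one of the two enantiotopic ketones to give A2.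
- In its favour: E4 and E5 arise together in one catalytic enantioselective step from an achiral compound. No material is lost to a resolution, ring E arrives at its final oxidation level, and the naphthalene is bought rather than built. On stereochemical economy, and on the step count up to the tetracycle, this plan is better than the chosen one.
- Against it: a cyclopent-4-ene-1,3-dione is a strong pi-acceptor for zerovalent nickel and is reducible by Mn. E5–H of A1 lies between two carbonyl groups and next to the ketal, so ketal opening is far easier than in 22. Oxidative addition also has to occur beside a fully substituted carbon.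
- Structurally, A2 still lacks C1. Acylation at C9a must then compete with the four activated positions of the naphthodioxine, which is the problem that the chosen plan solves by mechanism.
- Overall, the steps saved before A2 are likely to be spent again, with a regiochemical risk, after it.

Alternative 2: The cut is the C6–ketal carbon bond. In the forward sense TMSOTf would silylate the ketone of the ketene acetal A3, and the resulting naphthodioxinylium ion would be attacked by the naphthalene carbon next to the carbinol-bearing carbon to give A4.
- In its favour: the spiro carbon and ring D form in one mild step, no ketalisation of a hindered ketone is needed, and the cis fusion follows from geometry. On the way the ketal is made, it is the equal of the chosen plan.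
- Against it: the cation is stabilised by two aryloxy oxygens and a silyloxydiene, so it is a weak electrophile. The attacking carbon is not in conjugation with the methoxy group, whose activated positions lie elsewhere. The second ortho carbon can compete, and the tertiary silyloxy group of A3 is allylic to an electron-rich diene once the ketone is silylated, so it may ionise.
- A3 also needs its own enantioselective synthesis, and A4 shares with A2 the unsolved C9a acylation.
- In step economy it is comparable with the chosen plan, and in mechanistic security it is weaker.

Alternative 3: The cut is C3–C3a, the same bond that the chosen plan forms in step 16. In the forward sense Ph3PAuNTf2 (monovalent gold) would activate the terminal ynone A5, and the peri carbon would add to the alkyne terminus in a 6-endo-dig hydroarylation to give A6.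
- In its favour: the closure is a neutral, catalytic isomerisation without by-product. On mildness and atom economy it is better than the acid closure of step 16, and the final dealkylation is equal.
- Against it: A5 needs a propynoyl group on C9a of a finished, base-labile tetracycle. This again presupposes selective functionalisation of C9a, and a terminal ynone is a strong acceptor for any naphthol set free by ketal opening.
- It says nothing about how ring C and the C9/C9a pattern are made, so it complements rather than replaces the chosen key step.
- From 25 it is not shorter, because turning a methyl ketone into a terminal ynone takes at least as many steps as steps 15 and 16.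

Key step: step 14

Remark on the chemistry: 15–18 are racemates drawn as the enantiomer that is carried on to 28, the absolute configuration is fixed in step 12, and the atom maps of 22 and 25 onto 28 (regiochemistry and both stereocentres) were checked and need no correction.

Step 1
Reactants: 1 6-methoxy-1-indanone; 2 1,8-dihydroxynaphthalene
Product: 3 6-methoxy-2,3-dihydrospiro[indene-1,2'-naphtho[1,8-de][1,3]dioxine]
Conditions: p-TsOH·H2O (10 mol %), toluene, reflux, azeotropic removal of water
Reagents that add atoms: none
Why: Acid-catalysed ketalisation driven by removal of water; the peri diol forms an unstrained six-membered dioxine and benzo-fused cyclic ketones are its usual partners. The ketal comes first because it later directs the lithiation and decides which benzylic carbon becomes the spiro centre.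

Step 2
Reactants: 3 6-methoxy-2,3-dihydrospiro[indene-1,2'-naphtho[1,8-de][1,3]dioxine]
Product: 5 6-methoxy-2,3-dihydrospiro[indene-1,2'-naphtho[1,8-de][1,3]dioxine]-7-carbaldehyde, via 7-lithio ketal 4 (not isolated)
Conditions: n-BuLi, TMEDA, Et2O, 0 °C to rt; DMF, −78 °C to rt; H2O
Reagents that add atoms: N,N-dimethylformamide CN(C)C=O
Why: Directed ortho-metalation and formylation: C7–H lies between the methoxy group and the carbon bearing the ketal, so both oxygen donors cooperate at this one site as in 3-methoxybenzaldehyde acetals. The naphthalene C–H bonds next to the ketal oxygens have only one weak donor each.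

Step 3
Reactants: 5 6-methoxy-2,3-dihydrospiro[indene-1,2'-naphtho[1,8-de][1,3]dioxine]-7-carbaldehyde
Product: 6 6-methoxy-3-oxo-2,3-dihydrospiro[indene-1,2'-naphtho[1,8-de][1,3]dioxine]-7-carbaldehyde
Conditions: DDQ (2.5 equiv), 1,4-dioxane/H2O, rt to 60 °C
Reagents that add atoms: water O
Why: Benzylic oxidation by hydride abstraction: the C3 methylene is para to the methoxy group, the cation is trapped by water and the carbinol is oxidised again to the ketone. DDQ leaves a formyl group untouched, which chromium or peroxide reagents would not.

Step 4
Reactants: 6 6-methoxy-3-oxo-2,3-dihydrospiro[indene-1,2'-naphtho[1,8-de][1,3]dioxine]-7-carbaldehyde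
Product: 7 6-hydroxy-3-oxo-2,3-dihydrospiro[indene-1,2'-naphtho[1,8-de][1,3]dioxine]-7-carbaldehyde
Conditions: BCl3 (1.3 equiv), CH2Cl2, −78 °C to 0 °C; H2O
Reagents that add atoms: none
Why: Chelation-controlled cleavage of an aryl methyl ether ortho to a carbonyl group: boron bridges the formyl and methoxy oxygens and chloride removes the methyl group. The ketal oxygens are aryl-conjugated and hindered, so they should not compete at low temperature.

Step 5
Reactants: 7 6-hydroxy-3-oxo-2,3-dihydrospiro[indene-1,2'-naphtho[1,8-de][1,3]dioxine]-7-carbaldehyde
Product: 8 7-formyl-3-oxo-2,3-dihydrospiro[indene-1,2'-naphtho[1,8-de][1,3]dioxine]-6-yl trifluoromethanesulfonate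
Conditions: Tf2O, pyridine, CH2Cl2, 0 °C
Reagents that add atoms: trifluoromethanesulfonic anhydride O=S(=O)(OS(=O)(=O)C(F)(F)F)C(F)(F)F
Why: Sulfonylation of the phenol turns the oxygen into a leaving group for palladium. Pyridine is too weak a base to enolise the beta-ketal ketone.

Step 6
Reactants: 8 7-formyl-3-oxo-2,3-dihydrospiro[indene-1,2'-naphtho[1,8-de][1,3]dioxine]-6-yl trifluoromethanesulfonate; 9 propyne
Product: 10 3-oxo-6-(prop-1-yn-1-yl)-2,3-dihydrospiro[indene-1,2'-naphtho[1,8-de][1,3]dioxine]-7-carbaldehyde
Conditions: PdCl2(PPh3)2 (5 mol %), CuI (10 mol %), Et3N, DMF, propyne (1 atm), rt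
Reagents that add atoms: none
Why: Sonogashira coupling; oxidative addition to zerovalent palladium is helped by the ortho formyl and para acyl groups. The coupling is placed on an achiral, robust compound so that no amine base or copper salt meets ring E later.

Step 7
Reactants: 10 3-oxo-6-(prop-1-yn-1-yl)-2,3-dihydrospiro[indene-1,2'-naphtho[1,8-de][1,3]dioxine]-7-carbaldehyde
Product: 11 7-(dimethoxymethyl)-6-(prop-1-yn-1-yl)spiro[indene-1,2'-naphtho[1,8-de][1,3]dioxin]-3(2H)-one
Conditions: HC(OMe)3, p-TsOH·H2O (5 mol %), MeOH, rt
Reagents that add atoms: trimethyl orthoformate COC(OC)OC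
Why: Chemoselective acetalisation: the aldehyde reacts at room temperature while the conjugated aryl ketone does not. The acetal shields the formyl carbon from the enolate and organolithium steps.

Step 8
Reactants: 12 ethyl (Z)-3-iodoacrylate
Product: 13 (Z)-3-iodoprop-2-enal
Conditions: DIBAL-H (1.05 equiv), CH2Cl2, −78 °C; MeOH, aq. potassium sodium tartrate; dried solution used at once
Reagents that add atoms: none
Why: Partial reduction of an ester, which stops at the aluminium hemiacetal at −78 °C. The Z geometry is kept if the aldehyde is held cold, in the dark, and used directly.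

Step 9
Reactants: 11 7-(dimethoxymethyl)-6-(prop-1-yn-1-yl)spiro[indene-1,2'-naphtho[1,8-de][1,3]dioxin]-3(2H)-one; 13 (Z)-3-iodoprop-2-enal
Product: 15 (±)-(2R*,1'S*)-2-[(Z)-1-hydroxy-3-iodoprop-2-en-1-yl] derivative of 11 (anti aldol), via dicyclohexylboron enolate 14 (not isolated)
Conditions: (c-C6H11)2BCl, Et3N, Et2O, −78 °C to −10 °C; 13, −78 °C; MeOH, pH 7 buffer, H2O2, 0 °C
Reagents that add atoms: none
Why: Boron aldol addition: soft enolisation with a dialkylboron chloride and a tertiary amine avoids a free enolate that would expel naphthoxide from the neighbouring ketal carbon. The ring-locked E(O) enolate reacts through a closed chair transition state and should set E5 and E1 in the anti relation; the product is racemic.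

Step 10
Reactants: 15 (±)-anti aldol
Product: 16 (±)-trimethylsilyl ether of 15
Conditions: TMSCl, imidazole, CH2Cl2, 0 °C
Reagents that add atoms: chlorotrimethylsilane C[Si](C)(C)Cl
Why: Silylation removes the acidic proton before the organolithium step. The small trimethylsilyl group is chosen because after ring closure this oxygen sits on the concave face next to the ketal.

Step 11
Reactants: 16 (±)-trimethylsilyl ether of 15
Product: 18 (±)-(1R*,3aR*,8aR*)-7-(dimethoxymethyl)-6-(prop-1-yn-1-yl)-1,8a-dihydro-3aH-spiro[cyclopenta[a]indene-8,2'-naphtho[1,8-de][1,3]dioxine]-1,3a-diol, via cyclised E1 silyl ether 17 (not isolated)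
Conditions: t-BuLi (2.1 equiv), Et2O/THF, −78 °C; MeOH; then K2CO3, MeOH, rt
Reagents that add atoms: none
Why: Iodine–lithium exchange is faster than enolisation or addition of t-BuLi, and the (Z)-alkenyllithium adds to the ketone in a 5-exo-trig anionic cyclisation, a known route to cyclopentenols. The three-atom tether reaches only the carbonyl face on the side of the E5 substituent, so E4–OH ends cis to E5–H (cis-fused rings D and E). Carbonate in methanol then removes the silyl group, which is safe because 17 has no carbonyl group that could trigger ketal opening.

Step 12
Reactants: 18 (±)-tricyclic diol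
Product: 19 (3aR,8aS)-7-(dimethoxymethyl)-3a-hydroxy-6-(prop-1-yn-1-yl)-3a,8a-dihydro-1H-spiro[cyclopenta[a]indene-8,2'-naphtho[1,8-de][1,3]dioxin]-1-one
Conditions: Ru(p-cymene)[TsNCHPhCHPhNH] (2 mol %, from TsDPEN of the required handedness), acetone, 28 °C, stopped near 45 % conversion; chromatography
Reagents that add atoms: none
Why: Oxidative kinetic resolution by hydrogen transfer to acetone with a chiral divalent ruthenium amido complex, the reverse of asymmetric transfer hydrogenation, known for racemic secondary allylic alcohols and for cyclopent-2-ene-1,4-diols. The catalyst antipode that takes the hydride from the (1R) enantiomer of 18 is the one used, so E4 and E5 of 19 have the configuration of 28. The E1–H bond lies on the open convex face, and low conversion keeps the enantiomeric purity of the ketone high.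

Step 13
Reactants: 19 hydroxy enone acetal
Product: 22 (3aR,8aS)-1-oxo-6-(prop-1-yn-1-yl)-3a-(triethylsilyloxy)-3a,8a-dihydro-1H-spiro[cyclopenta[a]indene-8,2'-naphtho[1,8-de][1,3]dioxine]-7-carbaldehyde, via triethylsilyl ether acetal 20 (not isolated), via lutidinium mixed acetal triflate 21 (not isolated)
Conditions: TESOTf (3.5 equiv), 2,6-lutidine (5 equiv), CH2Cl2, 0 °C; then H2O, rt
Reagents that add atoms: triethylsilyl trifluoromethanesulfonate CC[Si](CC)(CC)OS(=O)(=O)C(F)(F)F; water O
Why: A silyl triflate with 2,6-lutidine silylates the hindered tertiary alcohol and, in excess, converts aldehyde acetals into lutidinium salts that water hydrolyses to the aldehyde, whereas ketals of ketones are left alone; both are known reactions. The medium stays buffered, so neither E5–H nor the spiroketal is endangered.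

Step 14
Reactants: 22 ortho-propynyl benzaldehyde; 23 ethoxyacetylene
Product: 25 C9a-acetyl C9-ethoxy naphthalene (rings B and C) carrying spiroketal ring D and the (E4R,E5S)-triethylsilyloxycyclopentenone ring E, via benzopyrylium aurate 24 (not isolated)
Conditions: AuCl3 (5 mol %), 4 Å MS, ClCH2CH2Cl, rt, 15 min; then 23 (3 equiv, slow addition), 40 °C
Reagents that add atoms: none
Why: AuCl3 (trivalent gold) binds the propynyl triple bond and the formyl oxygen adds to its methyl-bearing carbon in a 6-endo-dig closure, giving the 2-benzopyrylium-4-yl aurate 24. The polarised ynol ether 23 attacks the most electrophilic carbon of 24, the former formyl carbon (C7), with its unsubstituted terminus (C8), and the ethoxy-stabilised cationic carbon (C9) is captured by the gold-bearing carbon (C9a), a stepwise formal (4+2) addition across the 1,4-positions of the pyrylium ring. Cleavage of the C7–O bridge bond and loss of gold aromatise the new ring and leave the former pyrylium C–O unit as the acetyl group on C9a, so ring C is closed by a two-bond annulation while the transient pyrylium ring is opened again. The closest known reaction type is the gold- or copper-catalysed benzannulation of ortho-alkynylbenzaldehydes with alkynes and with enol ethers to 1-acylnaphthalenes; an alkoxyalkyne combines these two partner classes and is the only extension. No stereocentre is formed, and E4 and E5 sit across ring B from the reacting carbons in a neutral to weakly acidic medium. The step needs regioselectivity (ethoxy next to acetyl), which the polarity of 23 secures in the same sense as for terminal alkynes with cation-stabilising substituents, and chemoselectivity for 23 over the electron-poor enone of ring E, which the cationic, electron-demanding diene secures. Slow addition of 23 to pre-formed 24 and molecular sieves are meant to suppress hydration, oligomerisation and direct addition of 23 to the formyl group, and the silyl ether prevents addition of the carbinol to 23.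

Step 15
Reactants: 25 acetyl ethoxy naphthalene
Product: 26 3,3-diethoxypropanoyl analogue of 25 (beta-keto acetal)
Conditions: HC(OEt)3, BF3·OEt2, CH2Cl2, −30 °C to 0 °C; then 25, iPr2NEt, −78 °C to −20 °C
Reagents that add atoms: triethyl orthoformate CCOC(OCC)OCC
Why: Known alpha-(dialkoxymethyl)ation of ketones with a dialkoxycarbenium salt and a hindered amine at low temperature; only the acetyl group offers an unhindered CH3, E5 being tertiary and shielded. A hot amide acetal was rejected because its alkoxide would deprotonate E5, open the ketal and alkylate the freed naphthoxide irreversibly.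

Step 16
Reactants: 26 beta-keto acetal
Product: 27 spiropreussione B 9-O-ethyl ether
Conditions: TfOH (3 equiv), CH2Cl2 (high dilution), 0 °C to rt; H2O
Reagents that add atoms: none
Why: Intramolecular Friedel–Crafts reaction at the peri position, the classical closure of 1-naphthoylacetaldehyde equivalents to phenalenones: acid ionises the acetal, C3a (conjugated with the C9 ethoxy group, ortho position blocked) attacks C3, and loss of the second ethanol gives the enone of ring A. E4 resists ionisation because the cation would be conjugated with the electron-poor enone, ketal opening is reversible without water, and the silyl ether is expected to be cleaved.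

Step 17
Reactants: 27 spiropreussione B 9-O-ethyl ether
Product: 28 spiropreussione B
Conditions: BCl3 (3 equiv), CH2Cl2, −78 °C to −20 °C; H2O
Reagents that add atoms: none
Why: Chelation-controlled dealkylation as in step 4: boron bridges C1=O and the C9 oxygen of the vinylogous ester and chloride removes the ethyl group. The carbinol at most forms a borate that water cleaves, and both stereocentres are untouched.

Compound list

1 | 6-methoxy-1-indanone | COc1ccc2CCC(=O)c2c1 | starting material
2 | 1,8-dihydroxynaphthalene | Oc1cccc2cccc(O)c12 | starting material
3 | 6-methoxy-2,3-dihydrospiro[indene-1,2'-naphtho[1,8-de][1,3]dioxine] | COc1ccc2CCC3(Oc4cccc5cccc(O3)c45)c2c1 | intermediate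
4 | 7-lithio derivative of 3 | COc1ccc2CCC3(Oc4cccc5cccc(O3)c45)c2c1[Li] | intermediate
5 | 6-methoxy-2,3-dihydrospiro[indene-1,2'-naphtho[1,8-de][1,3]dioxine]-7-carbaldehyde | COc1ccc2CCC3(Oc4cccc5cccc(O3)c45)c2c1C=O | intermediate
6 | 6-methoxy-3-oxo-2,3-dihydrospiro[indene-1,2'-naphtho[1,8-de][1,3]dioxine]-7-carbaldehyde | COc1ccc2C(=O)CC3(Oc4cccc5cccc(O3)c45)c2c1C=O | intermediate
7 | 6-hydroxy-3-oxo-2,3-dihydrospiro[indene-1,2'-naphtho[1,8-de][1,3]dioxine]-7-carbaldehyde | Oc1ccc2C(=O)CC3(Oc4cccc5cccc(O3)c45)c2c1C=O | intermediate
8 | 7-formyl-3-oxo-2,3-dihydrospiro[indene-1,2'-naphtho[1,8-de][1,3]dioxine]-6-yl trifluoromethanesulfonate | O=Cc1c(OS(=O)(=O)C(F)(F)F)ccc2C(=O)CC3(Oc4cccc5cccc(O3)c45)c12 | intermediate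
9 | propyne | CC#C | starting material
10 | 3-oxo-6-(prop-1-yn-1-yl)-2,3-dihydrospiro[indene-1,2'-naphtho[1,8-de][1,3]dioxine]-7-carbaldehyde | CC#Cc1ccc2C(=O)CC3(Oc4cccc5cccc(O3)c45)c2c1C=O | intermediate
11 | 7-(dimethoxymethyl)-6-(prop-1-yn-1-yl)spiro[indene-1,2'-naphtho[1,8-de][1,3]dioxin]-3(2H)-one | CC#Cc1ccc2C(=O)CC3(Oc4cccc5cccc(O3)c45)c2c1C(OC)OC | intermediate
12 | ethyl (Z)-3-iodoacrylate | CCOC(=O)/C=C\I | starting material
13 | (Z)-3-iodoprop-2-enal | O=C/C=C\I | intermediate
14 | dicyclohexylboron enolate of 11 | CC#Cc1ccc2C(OB(C6CCCCC6)C7CCCCC7)=CC3(Oc4cccc5cccc(O3)c45)c2c1C(OC)OC | intermediate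
15 | (±)-(2R*,1'S*)-2-[(Z)-1-hydroxy-3-iodoprop-2-en-1-yl] derivative of 11, anti aldol, racemate, relative configuration shown | CC#Cc1ccc2C(=O)[C@@H]([C@H](O)/C=C\I)C3(Oc4cccc5cccc(O3)c45)c2c1C(OC)OC | intermediate
16 | (±)-trimethylsilyl ether of 15, racemate | CC#Cc1ccc2C(=O)[C@@H]([C@H](O[Si](C)(C)C)/C=C\I)C3(Oc4cccc5cccc(O3)c45)c2c1C(OC)OC | intermediate
17 | (±)-(1R*,3aR*,8aR*) cis-fused tricyclic 3a-carbinol, E1 trimethylsilyl ether, racemate | CC#Cc1ccc2c(c1C(OC)OC)C1(Oc3cccc4cccc(c34)O1)[C@@H]1[C@H](O[Si](C)(C)C)C=C[C@]21O | intermediate
18 | (±)-(1R*,3aR*,8aR*)-7-(dimethoxymethyl)-6-(prop-1-yn-1-yl)-1,8a-dihydro-3aH-spiro[cyclopenta[a]indene-8,2'-naphtho[1,8-de][1,3]dioxine]-1,3a-diol, racemate | CC#Cc1ccc2c(c1C(OC)OC)C1(Oc3cccc4cccc(c34)O1)[C@@H]1[C@H](O)C=C[C@]21O | intermediate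
19 | (3aR,8aS)-7-(dimethoxymethyl)-3a-hydroxy-6-(prop-1-yn-1-yl)-3a,8a-dihydro-1H-spiro[cyclopenta[a]indene-8,2'-naphtho[1,8-de][1,3]dioxin]-1-one | CC#Cc1ccc2c(c1C(OC)OC)C1(Oc3cccc4cccc(c34)O1)[C@@H]1C(=O)C=C[C@]21O | intermediate
20 | triethylsilyl ether of 19 | CC#Cc1ccc2c(c1C(OC)OC)C1(Oc3cccc4cccc(c34)O1)[C@@H]1C(=O)C=C[C@]21O[Si](CC)(CC)CC | intermediate
21 | 2,6-lutidinium mixed acetal triflate from 20 | CC#Cc1ccc2c(c1C(OC)[n+]5c(C)cccc5C)C1(Oc3cccc4cccc(c34)O1)[C@@H]1C(=O)C=C[C@]21O[Si](CC)(CC)CC.[O-]S(=O)(=O)C(F)(F)F | intermediate
22 | (3aR,8aS)-1-oxo-6-(prop-1-yn-1-yl)-3a-(triethylsilyloxy)-3a,8a-dihydro-1H-spiro[cyclopenta[a]indene-8,2'-naphtho[1,8-de][1,3]dioxine]-7-carbaldehyde | CC#Cc1ccc2c(c1C=O)C1(Oc3cccc4cccc(c34)O1)[C@@H]1C(=O)C=C[C@]21O[Si](CC)(CC)CC | intermediate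
23 | ethoxyacetylene | CCOC#C | starting material
24 | 3-methyl-2-benzopyrylium-4-yl trichloroaurate derived from 22 | CC1=C([Au-](Cl)(Cl)Cl)c2ccc3c(c2C=[O+]1)C1(Oc4cccc5cccc(c45)O1)[C@@H]1C(=O)C=C[C@]31O[Si](CC)(CC)CC | intermediate
25 | 1-acetyl-2-ethoxynaphthalene fused through its C5–C6 bond to spiroketal ring D and the (E4R,E5S)-triethylsilyloxycyclopentenone | CCOc1ccc2c(c1C(C)=O)ccc3c2C1(Oc2cccc4cccc(c24)O1)[C@@H]1C(=O)C=C[C@]31O[Si](CC)(CC)CC | intermediate
26 | 3,3-diethoxypropanoyl analogue of 25 | CCOc1ccc2c(c1C(=O)CC(OCC)OCC)ccc3c2C1(Oc2cccc4cccc(c24)O1)[C@@H]1C(=O)C=C[C@]31O[Si](CC)(CC)CC | intermediate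
27 | spiropreussione B 9-O-ethyl ether | O=C1C=Cc2cc3c(c4ccc(OCC)c1c24)C1(Oc2cccc4cccc(c24)O1)[C@@H]1C(=O)C=C[C@]31O | intermediate
28 | spiropreussione B (E4 R, E5 S) | O=C1C=Cc2cc3c(c4ccc(O)c1c24)C1(Oc2cccc4cccc(c24)O1)[C@@H]1C(=O)C=C[C@]31O | target

Total step count: 17. Longest linear sequence: 16 (steps 1–7 and 9–17; step 8 is a one-step side branch).

Least certain steps

Step 14 (key step). The ynol ether may be used up faster than the benzopyrylium ion captures it. Possible causes are gold- or acid-induced hydration and oligomerisation, or Lewis-acid-promoted addition to the formyl group followed by collapse to an unsaturated ester. In addition, the approach to C7 passes close to the two ketal oxygens. The fallback sets out from 22 and replaces the alkyne by an enol-type partner. 1,1-Diethoxyethene with AuBr3 in ClCH2CH2Cl, the enol-ether variant of the benzopyrylium annulation, should give the 1-acetyl-2,2-diethoxy-1,2-dihydronaphthalene F1. This aromatises by loss of ethanol, on its own or with pyridinium tosylate, and rejoins the route at 25.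

Step 9. The enolate may expel naphthoxide from the neighbouring ketal carbon, because the C–O bonds are aligned with the enolate pi system. The iodoenal may also isomerise from Z to E, and the anti selectivity may be incomplete. The fallback sets out from 11. Pyrrolidone hydrotribromide in THF gives the 2-bromo ketone F2. Nickel-free CrCl2 with LiI in THF in the presence of 13 then forms a non-basic trivalent chromium enolate (chromium Reformatsky reaction) that adds to the aldehyde as it is formed. After separation of diastereomers the route is rejoined at 15.

Step 11. The alkenyllithium may act as a base towards E5–H, which leads to protonation of the anion and opening of the ketal instead of ring closure. The silyloxy group on the concave side also slows the closure. The fallback sets out from 16 and replaces the preformed carbanion by a catalytic reductive cyclisation. NiBr2(2,2'-bipyridine) with Mn powder in DMF generates a weakly basic alkenylnickel that adds to the tethered ketone, as is known for aryl and alkenyl halides. This fallback passes through no new compound (F0) and rejoins the route at 17.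

Step 12. The catalyst may discriminate poorly between the enantiomers, or turn over slowly, because the carbinol is flanked by the bulky ketal. The enantiomeric purity of a ketone formed in a kinetic resolution also falls as conversion rises. The fallback sets out from 18 and resolves by acylation instead of oxidation.
- Candida antarctica lipase B with vinyl acetate in MTBE should, by the empirical size rule for secondary alcohols, acylate the wanted (1R) enantiomer to the E1 monoacetate F3.
- After separation, K2CO3 in MeOH returns enantioenriched 18. This is safe because no carbonyl group is present.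
- MnO2 in CH2Cl2 oxidises the allylic alcohol, and the route is rejoined at 19.

Step 16. The acetal may simply lose ethanol to a resonance-stabilised beta-ethoxy enone that is too weak an electrophile. Forcing the acid may then lead to ketal cleavage or to intermolecular attack on the naphthodioxine rings. The fallback sets out from 25 and closes ring A at the saturated level.
- Paraformaldehyde with iPr2NH·CF3CO2H in THF (Mannich methylenation) gives the aryl vinyl ketone F4, which has no donor on the double bond.
- A mild Lewis acid, Sc(OTf)3 in CH2Cl2/(CF3)2CHOH, should bring about the peri conjugate Friedel–Crafts alkylation to the 2,3-dihydrophenalenone F5.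
- DDQ dehydrogenates this to the silylated ethoxyphenalenone F6.
- BCl3 then removes the ethyl and silyl groups together, and the route is rejoined at 28.

Step 3. The formyl group lowers the donor power of the anisole ring, so hydride abstraction may be slow. The oxidant may instead engage the more electron-rich naphthodioxine, and the warm aqueous medium may start to open the new beta-keto ketal. The fallback sets out from 3 and oxidises before the formyl group is present.
- DDQ in aqueous dioxane gives the methoxy keto ketal F7.
- NaBH4 gives the indanol F8.
- TBSCl with imidazole gives its tert-butyldimethylsilyl ether F9.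
- n-BuLi/TMEDA and then DMF gives the formylated silyl ether F10.
- Bu4NF gives the hydroxy aldehyde F11.
- MnO2 oxidises the benzylic alcohol, and the route is rejoined at 6.

Further compounds

F1 | step 14 | 1-acetyl-2,2-diethoxy-1,2-dihydronaphthalene analogue of 25 | CCOC1(OCC)C=Cc2c(C1C(C)=O)ccc3c2C1(Oc2cccc4cccc(c24)O1)[C@@H]1C(=O)C=C[C@]31O[Si](CC)(CC)CC
F2 | step 9 | 2-bromo derivative of 11 | CC#Cc1ccc2C(=O)C(Br)C3(Oc4cccc5cccc(O3)c45)c2c1C(OC)OC
F0 | step 11 | none | none
F3 | step 12 | (1R,3aR,8aR) E1 monoacetate of 18 | CC#Cc1ccc2c(c1C(OC)OC)C1(Oc3cccc4cccc(c34)O1)[C@@H]1[C@H](OC(C)=O)C=C[C@]21O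
F4 | step 16 | propenoyl (aryl vinyl ketone) analogue of 25 | CCOc1ccc2c(c1C(=O)C=C)ccc3c2C1(Oc2cccc4cccc(c24)O1)[C@@H]1C(=O)C=C[C@]31O[Si](CC)(CC)CC
F5 | step 16 | 9-ethoxy-2,3-dihydrophenalen-1-one, E4 triethylsilyl ether | O=C1CCc2cc3c(c4ccc(OCC)c1c24)C1(Oc2cccc4cccc(c24)O1)[C@@H]1C(=O)C=C[C@]31O[Si](CC)(CC)CC
F6 | step 16 | spiropreussione B 9-O-ethyl ether, E4 triethylsilyl ether | O=C1C=Cc2cc3c(c4ccc(OCC)c1c24)C1(Oc2cccc4cccc(c24)O1)[C@@H]1C(=O)C=C[C@]31O[Si](CC)(CC)CC
F7 | step 3 | 6-methoxyspiro[indene-1,2'-naphtho[1,8-de][1,3]dioxin]-3(2H)-one | COc1ccc2C(=O)CC3(Oc4cccc5cccc(O3)c45)c2c1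
F8 | step 3 | 6-methoxy-2,3-dihydrospiro[indene-1,2'-naphtho[1,8-de][1,3]dioxin]-3-ol (racemic) | COc1ccc2C(O)CC3(Oc4cccc5cccc(O3)c45)c2c1
F9 | step 3 | tert-butyldimethylsilyl ether of F8 | COc1ccc2C(O[Si](C)(C)C(C)(C)C)CC3(Oc4cccc5cccc(O3)c45)c2c1
F10 | step 3 | 7-formyl derivative of F9 | COc1ccc2C(O[Si](C)(C)C(C)(C)C)CC3(Oc4cccc5cccc(O3)c45)c2c1C=O
F11 | step 3 | 3-hydroxy-6-methoxy-2,3-dihydrospiro[indene-1,2'-naphtho[1,8-de][1,3]dioxine]-7-carbaldehyde | COc1ccc2C(O)CC3(Oc4cccc5cccc(O3)c45)c2c1C=O
A1 | alternative 1 | 2-[2-(2-bromo-6-methoxynaphthalen-1-yl)naphtho[1,8-de][1,3]dioxin-2-yl]cyclopent-4-ene-1,3-dione | COc1ccc2c(c1)ccc(Br)c2C1(Oc3cccc4cccc(c34)O1)C1C(=O)C=CC1=O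
A2 | alternative 1 | methoxynaphthalene-fused spiroketal hydroxy enone | COc1ccc2c(c1)ccc3c2C1(Oc2cccc4cccc(c24)O1)[C@@H]1C(=O)C=C[C@]31O
A3 | alternative 2 | 4-(6-methoxynaphthalen-2-yl)-5-(naphtho[1,8-de][1,3]dioxin-2-ylidene)-4-(triethylsilyloxy)cyclopent-2-en-1-one, carbinol configured as in 28 | COc1ccc2c(c1)ccc(c2)[C@@]1(O[Si](CC)(CC)CC)C=CC(=O)C1=C5Oc6cccc7cccc(O5)c67
A4 | alternative 2 | triethylsilyl ether of A2 | COc1ccc2c(c1)ccc3c2C1(Oc2cccc4cccc(c24)O1)[C@@H]1C(=O)C=C[C@]31O[Si](CC)(CC)CC
A5 | alternative 3 | C9a propynoyl (terminal ynone) derivative of A4 | COc1ccc2c(c1C(=O)C#C)ccc3c2C1(Oc2cccc4cccc(c24)O1)[C@@H]1C(=O)C=C[C@]31O[Si](CC)(CC)CC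
A6 | alternative 3 | spiropreussione B methyl ether, E4 triethylsilyl ether | O=C1C=Cc2cc3c(c4ccc(OC)c1c24)C1(Oc2cccc4cccc(c24)O1)[C@@H]1C(=O)C=C[C@]31O[Si](CC)(CC)CC
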